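**Strategy.** The bicyclo[2.2.2]octane is disconnected by a retro-Diels–Alder into (R)-sorbicillinol and an exo-methylene dioxanone dienophile (last step). Everything rests on how the dienophile's cyclohexene (numbered from the ester carbon C1) is made. C1, which lies between vinylic C2–H and the C6 methylene, is inserted as a CH(CO2Me) unit into the C(=O)–CH2 bond of an epoxycyclopentanone by BF3-promoted methyl diazoacetate homologation. One operation enlarges the five-membered ring to the six-membered β-keto ester with all ring carbons and the ester in place. The precursor, a trans-4-silyloxy-2,3-epoxycyclopentanone, already holds the three oxygenated carbons: C5–O is bought with (R)-4-silyloxycyclopentenone, the C3/C4 oxygens are relayed from it.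

Key step: step 3

Assumption: compounds 1, 9, 15 and 18 are taken as catalogue items, and the C1 configuration of 19 is assigned after the separation in step 11 (crystallography or CD), because the Wessely step is not stereoselective.

Step 1
Reactants: 1 (R)-4-[(tert-butyldimethylsilyl)oxy]cyclopent-2-en-1-one
Product: 2 (1S,4R,5R)-4-[(tert-butyldimethylsilyl)oxy]-6-oxabicyclo[3.1.0]hexan-2-one (oxirane trans to OTBS)
Conditions: 30% aq. H2O2, NaOH (cat.), MeOH, −20 °C
Reagents that add atoms: hydrogen peroxide, OO
Why: Weitz–Scheffer nucleophilic epoxidation: hydroperoxide adds to C3 of the enone on the face anti to the bulky C4 silyloxy group and the enolate closes the oxirane, so both new stereocentres are set trans to OTBS by substrate control.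

Step 2
Reactants: 3 glycine methyl ester hydrochloride
Product: 4 methyl diazoacetate
Conditions: NaNO2, H2SO4 (cat.), CH2Cl2/H2O, −5 °C
Reagents that add atoms: sodium nitrite, [Na+].[O-]N=O
Why: Diazotisation of an α-amino ester; the ester-acidified diazonium loses a proton to give the stabilised diazo compound, which is used as a dried CH2Cl2 solution.

Step 3
Reactants: 2 (1S,4R,5R)-4-[(tert-butyldimethylsilyl)oxy]-6-oxabicyclo[3.1.0]hexan-2-one; 4 methyl diazoacetate
Product: 5 methyl (1S,5R,6R)-5-[(tert-butyldimethylsilyl)oxy]-2-oxo-7-oxabicyclo[4.1.0]heptane-3-carboxylate (C3 epimers/enol)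
Conditions: BF3·OEt2 (1.1 equiv), CH2Cl2, −78 → −30 °C
Reagents that add atoms: none
Why: BF3 activates the ketone of 2, the nucleophilic diazo carbon of 4 adds to it, and the β-oxido diazonium intermediate loses N2 with 1,2-shift of a ring C–C bond (Tiffeneau–Demjanov/Büchner–Curtius–Schlotterbeck-type homologation). The closest known reaction type is the BF3·OEt2- or Et3O+BF4−-promoted conversion of cycloalkanones into ring-enlarged 2-oxocycloalkanecarboxylates with diazoacetates. No ring is closed: the cyclopentanone is enlarged to the cyclohexanone by migratory insertion of the CH(CO2Me) carbon between C2 (carbonyl) and C3 (CH2), so that the inserted carbon becomes the ester-bearing ring carbon and the former carbonyl carbon the future vinylic CH. The three existing stereocentres (C4–O and the two oxirane carbons) lie outside the migrating bond and are carried through untouched, while the new α-carbon of the β-keto ester is configurationally labile (enol) and is erased in step 5. The step needs migration of the CH2 carbon instead of the oxirane carbon, which is secured by the electron-withdrawing oxirane oxygen that lowers the migratory aptitude of C1. It also needs the carbonyl to react before the acid-labile oxirane, which the low temperature and the high electrophilicity of the α-oxygenated ketone should secure.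

Step 4
Reactants: 5 methyl (1S,5R,6R)-5-[(tert-butyldimethylsilyl)oxy]-2-oxo-7-oxabicyclo[4.1.0]heptane-3-carboxylate
Product: 6 methyl 5-[(tert-butyldimethylsilyl)oxy]-2-hydroxy-7-oxabicyclo[4.1.0]heptane-3-carboxylate (oxirane and C5 as in 5; mixture at C2/C3)
Conditions: NaBH4, MeOH, −20 °C
Reagents that add atoms: none
Why: Borohydride reduction of the ketone tautomer of the β-keto ester leaves oxirane, ester and silyl ether untouched; the carbinol and α-carbon are formed as a mixture, which is harmless because both centres become sp2 in step 5.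

Step 5
Reactants: 6 methyl 5-[(tert-butyldimethylsilyl)oxy]-2-hydroxy-7-oxabicyclo[4.1.0]heptane-3-carboxylate
Product: 8 methyl (1R,5R,6R)-5-[(tert-butyldimethylsilyl)oxy]-7-oxabicyclo[4.1.0]hept-2-ene-3-carboxylate, via mesylate 7 (not isolated)
Conditions: MsCl, Et3N, CH2Cl2, 0 °C; then DBU, 0 °C → rt
Reagents that add atoms: methanesulfonyl chloride, CS(=O)(=O)Cl (its atoms are held only by intermediate 7)
Why: Mesylation followed by E1cB elimination through the ester enolate: only the α-H next to the ester is acidic, so the double bond can only form between the former carbonyl carbon and the ester-bearing carbon, and the oxirane is not touched.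

Step 6
Reactants: 9 methyl (2R)-oxirane-2-carboxylate
Product: 10 methyl (2S)-3-chloro-2-hydroxypropanoate
Conditions: HCl (2 M in Et2O), CH2Cl2, 0 °C
Reagents that add atoms: hydrogen chloride, Cl
Why: Acid-mediated SN2 opening of a glycidic ester by chloride at the unsubstituted C3 (away from the ester), so C2 is not touched and keeps its configuration (the descriptor changes from R to S by priority only).

Step 7
Reactants: 8 methyl (1R,5R,6R)-5-[(tert-butyldimethylsilyl)oxy]-7-oxabicyclo[4.1.0]hept-2-ene-3-carboxylate; 10 methyl (2S)-3-chloro-2-hydroxypropanoate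
Product: 12 methyl (3S,4aS,8R,8aR)-8-[(tert-butyldimethylsilyl)oxy]-3-(chloromethyl)-2-oxo-2,3,4a,7,8,8a-hexahydro-1,4-benzodioxine-6-carboxylate, via hydroxy ester 11 (not isolated)
Conditions: 10 (3 equiv), BF3·OEt2 (0.2 equiv), CH2Cl2, −20 → 0 °C; evaporate; then CSA (cat.), PhMe, 80 °C
Reagents that add atoms: none
Why: Lewis-acid-catalysed alcoholysis of a vinyl oxirane: the alcohol attacks the allylic oxirane carbon C1 with inversion (trans-diaxial opening; the other oxirane carbon is shielded and deactivated by the neighbouring OTBS), which sets the ether carbon trans to the liberated C4–OH and gives the all-trans triad, and acid-catalysed transesterification of the trans-hydroxy ester then closes the six-membered lactone; the side-chain stereocentre brought in with 10 is erased in step 8.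

Step 8
Reactants: 12 methyl (3S,4aS,8R,8aR)-8-[(tert-butyldimethylsilyl)oxy]-3-(chloromethyl)-2-oxo-2,3,4a,7,8,8a-hexahydro-1,4-benzodioxine-6-carboxylate
Product: 13 methyl (4aS,8R,8aR)-8-[(tert-butyldimethylsilyl)oxy]-3-methylidene-2-oxo-2,3,4a,7,8,8a-hexahydro-1,4-benzodioxine-6-carboxylate
Conditions: DBU, CH2Cl2, 0 °C
Reagents that add atoms: none
Why: E1cB dehydrochlorination: the lactone α-H (also α to the ether oxygen) is removed by DBU and chloride leaves, and since no other β-hydrogen exists only the exocyclic methylene can form.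

Step 9
Reactants: 13 methyl (4aS,8R,8aR)-8-[(tert-butyldimethylsilyl)oxy]-3-methylidene-2-oxo-2,3,4a,7,8,8a-hexahydro-1,4-benzodioxine-6-carboxylate
Product: 14 methyl (4aS,8R,8aS)-8-hydroxy-3-methylidene-2-oxo-2,3,4a,7,8,8a-hexahydro-1,4-benzodioxine-6-carboxylate
Conditions: HF·pyridine, pyridine/THF, 0 °C → rt
Reagents that add atoms: none
Why: Fluoride-driven cleavage of the secondary TBS ether under buffered acidic conditions that spare the lactone, the captodative enol ether and the enoate; no stereocentre is touched.

Step 10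
Reactants: 15 2,4-dimethylbenzene-1,3-diol; 16 sorbic acid, (2E,4E)-hexa-2,4-dienoic acid
Product: 17 sorbicillin, (2E,4E)-1-(2,4-dihydroxy-3,5-dimethylphenyl)hexa-2,4-dien-1-one
Conditions: BF3·OEt2 (neat), 100 °C
Reagents that add atoms: none
Why: BF3-mediated Friedel–Crafts acylation at C6, the only free ring position that is ortho/para to both hydroxyl groups.

Step 11
Reactants: 17 sorbicillin; 18 (S)-2-methoxy-2-phenylacetic acid
Product: 19 (1R)-3-[(2E,4E)-hexa-2,4-dienoyl]-4-hydroxy-1,5-dimethyl-6-oxocyclohexa-2,4-dien-1-yl (2S)-2-methoxy-2-phenylacetate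
Conditions: Pb(OAc)4 pre-equilibrated with excess 18, CH2Cl2, 0 °C → rt; chromatographic separation of the C1 epimers
Reagents that add atoms: none
Why: Modified Wessely oxidation: the aryloxy-lead(IV) carboxylate delivers the carboxylate to the methyl-bearing C5 of sorbicillin (ortho to the free 4-OH and para to the chelated 2-OH, less hindered than C3) to give the o-quinol ester; no induction is relied on, the two C1 epimers are diastereomers because of the (S)-acyl group and are separated by chromatography, the (1R)-ester being carried on.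

Step 12
Reactants: 19 (1R)-3-[(2E,4E)-hexa-2,4-dienoyl]-4-hydroxy-1,5-dimethyl-6-oxocyclohexa-2,4-dien-1-yl (2S)-2-methoxy-2-phenylacetate; 14 methyl (4aS,8R,8aS)-8-hydroxy-3-methylidene-2-oxo-2,3,4a,7,8,8a-hexahydro-1,4-benzodioxine-6-carboxylate
Product: 21 target CNP0259039.2 (spiro-fused bicyclo[2.2.2]octane/benzodioxinone adduct; lactone C=O syn to the enolised diketone bridge; tertiary OH syn to the dienophile-derived bridge), via (R)-sorbicillinol 20 (not isolated)
Conditions: KOH, THF/H2O, 0 °C; 1 M HCl, extraction into CH2Cl2 at 0 °C; then 14 (limiting), CH2Cl2, rt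
Reagents that add atoms: none
Why: Saponification unmasks the o-quinol 20, which after acidification acts as the cyclic diene in a Diels–Alder reaction with the captodative exo-methylene of 14 (used as the limiting partner to outrun dimerisation of 20): the CH2 terminus bonds to the unsubstituted ring CH and the spiro carbon to the methyl-bearing terminus, the dienophile adds to the face syn to the carbinol OH and with the lactone C=O endo, which sets the two bridgeheads and the spiro centre relative to the (R)-carbinol.

**Compound list**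

1 | (R)-4-[(tert-butyldimethylsilyl)oxy]cyclopent-2-en-1-one | O=C1C[C@@H](O[Si](C)(C)C(C)(C)C)C=C1 | starting material
2 | (1S,4R,5R)-4-[(tert-butyldimethylsilyl)oxy]-6-oxabicyclo[3.1.0]hexan-2-one | O=C1C[C@@H](O[Si](C)(C)C(C)(C)C)[C@@H]2O[C@H]12 | intermediate
3 | glycine methyl ester hydrochloride | COC(=O)C[NH3+].[Cl-] | starting material
4 | methyl diazoacetate | COC(=O)C=[N+]=[N-] | intermediate
5 | methyl (1S,5R,6R)-5-[(tert-butyldimethylsilyl)oxy]-2-oxo-7-oxabicyclo[4.1.0]heptane-3-carboxylate (C3 not defined) | COC(=O)C1C[C@@H](O[Si](C)(C)C(C)(C)C)[C@@H]2O[C@@H]2C1=O | intermediate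
6 | methyl 5-[(tert-butyldimethylsilyl)oxy]-2-hydroxy-7-oxabicyclo[4.1.0]heptane-3-carboxylate (C2/C3 mixture) | COC(=O)C1C[C@@H](O[Si](C)(C)C(C)(C)C)[C@@H]2O[C@@H]2C1O | intermediate
7 | 2-O-methanesulfonate of 6 | COC(=O)C1C[C@@H](O[Si](C)(C)C(C)(C)C)[C@@H]2O[C@@H]2C1OS(C)(=O)=O | intermediate
8 | methyl (1R,5R,6R)-5-[(tert-butyldimethylsilyl)oxy]-7-oxabicyclo[4.1.0]hept-2-ene-3-carboxylate | COC(=O)C1=C[C@H]2O[C@H]2[C@H](O[Si](C)(C)C(C)(C)C)C1 | intermediate
9 | methyl (2R)-oxirane-2-carboxylate (methyl (R)-glycidate) | COC(=O)[C@H]1CO1 | starting material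
10 | methyl (2S)-3-chloro-2-hydroxypropanoate | COC(=O)[C@H](O)CCl | intermediate
11 | methyl (3S,4R,5R)-5-[(tert-butyldimethylsilyl)oxy]-3-{[(2S)-3-chloro-1-methoxy-1-oxopropan-2-yl]oxy}-4-hydroxycyclohex-1-ene-1-carboxylate | COC(=O)[C@@H](CCl)O[C@H]1C=C(C(=O)OC)C[C@@H](O[Si](C)(C)C(C)(C)C)[C@@H]1O | intermediate
12 | methyl (3S,4aS,8R,8aR)-8-[(tert-butyldimethylsilyl)oxy]-3-(chloromethyl)-2-oxo-2,3,4a,7,8,8a-hexahydro-1,4-benzodioxine-6-carboxylate | ClC[C@H]1O[C@H]2C=C(C(=O)OC)C[C@@H](O[Si](C)(C)C(C)(C)C)[C@@H]2OC1=O | intermediate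
13 | methyl (4aS,8R,8aR)-8-[(tert-butyldimethylsilyl)oxy]-3-methylidene-2-oxo-2,3,4a,7,8,8a-hexahydro-1,4-benzodioxine-6-carboxylate | C=C1O[C@H]2C=C(C(=O)OC)C[C@@H](O[Si](C)(C)C(C)(C)C)[C@@H]2OC1=O | intermediate
14 | methyl (4aS,8R,8aS)-8-hydroxy-3-methylidene-2-oxo-2,3,4a,7,8,8a-hexahydro-1,4-benzodioxine-6-carboxylate | C=C1O[C@H]2C=C(C(=O)OC)C[C@@H](O)[C@@H]2OC1=O | intermediate
15 | 2,4-dimethylbenzene-1,3-diol | Cc1ccc(O)c(C)c1O | starting material
16 | sorbic acid | C/C=C/C=C/C(=O)O | starting material
17 | sorbicillin | C/C=C/C=C/C(=O)c1cc(C)c(O)c(C)c1O | intermediate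
18 | (S)-2-methoxy-2-phenylacetic acid | CO[C@H](C(=O)O)c1ccccc1 | starting material
19 | (1R)-3-[(2E,4E)-hexa-2,4-dienoyl]-4-hydroxy-1,5-dimethyl-6-oxocyclohexa-2,4-dien-1-yl (2S)-2-methoxy-2-phenylacetate | C/C=C/C=C/C(=O)C1=C[C@@](C)(OC(=O)[C@@H](OC)c2ccccc2)C(=O)C(C)=C1O | intermediate
20 | (R)-sorbicillinol | C/C=C/C=C/C(=O)C1=C[C@@](C)(O)C(=O)C(C)=C1O | intermediate
21 | target CNP0259039.2 | C/C=C/C=C/C(O)=C1/C(=O)[C@@]2(C)C(=O)[C@](C)(O)[C@@H]1C[C@]21O[C@H]2C=C(C(=O)OC)C[C@@H](O)[C@@H]2OC1=O | target

**Totals.** Total step count: 12. Longest linear sequence: 8 steps (1, 3, 4, 5, 7, 8, 9, 12).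

**Steps most likely to fail**

Step 3 (key step). Lewis-acid-induced opening or acyl-shift rearrangement of the oxirane and loss of the β-silyloxy group may outrun carbonyl addition, and the betaine may collapse to a spiro-oxirane instead of migrating. Fallback: from 2, the lithium salt of 4 (LDA, THF, −78 °C) is added to the ketone under basic conditions to give the diazo alcohol methyl 2-diazo-2-[4-(tert-butyldimethylsilyloxy)-2-hydroxy-6-oxabicyclo[3.1.0]hexan-2-yl]acetate F1. Rh2(OAc)4 (cat., CH2Cl2, rt) then generates the rhodium carbene, whose 1,2-shift of the CH2 ring carbon gives 5, where the route is rejoined.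

Step 7. The weakly nucleophilic hydroxy ester may add too slowly, so that Lewis-acid isomerisation of the vinyl oxirane or attack at the wrong oxirane carbon takes over. Fallback: from 8, HClO4 in THF/H2O opens the oxirane at the allylic carbon to the trans-diol methyl (3S,4R,5R)-5-[(tert-butyldimethylsilyl)oxy]-3,4-dihydroxycyclohex-1-ene-1-carboxylate F2. Rh2(OAc)4-catalysed O–H insertion of triethyl diazophosphonoacetate into the less hindered allylic 3-OH (benzene, 80 °C) gives the phosphonoacetate ether F3. NaH in THF closes the lactone to the 3-(diethoxyphosphoryl)dioxanone F4, and paraformaldehyde added to the same flask gives 13 by Horner–Wadsworth–Emmons olefination, where the route is rejoined.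

Step 12. Dimerisation of 20 may outrun the cross-cycloaddition with the hindered 1,1-disubstituted dienophile, and endo/exo control may be poor. Fallback: from 17, a Wessely oxidation in the presence of chloroacetic acid (Pb(OAc)4, CH2Cl2) gives the racemic o-quinol chloroacetate F5, which does not dimerise at room temperature. Heated with 14 (PhMe, 80 °C) it should give the O-chloroacetyl derivative of 21 F6 beside the adduct of the other diene enantiomer F7, which is removed by chromatography. Thiourea/NaHCO3 (EtOH, 50 °C) then cleaves the chloroacetate of F6 and the route comes back at 21.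

**Further compounds**

F1 | step 3 | methyl 2-diazo-2-[4-(tert-butyldimethylsilyloxy)-2-hydroxy-6-oxabicyclo[3.1.0]hexan-2-yl]acetate (carbinol configuration not defined) | COC(=O)C(=[N+]=[N-])C1(O)C[C@@H](O[Si](C)(C)C(C)(C)C)[C@@H]2O[C@H]12
F2 | step 7 | methyl (3S,4R,5R)-5-[(tert-butyldimethylsilyl)oxy]-3,4-dihydroxycyclohex-1-ene-1-carboxylate | O[C@H]1C=C(C(=O)OC)C[C@@H](O[Si](C)(C)C(C)(C)C)[C@@H]1O
F3 | step 7 | 3-O-[1-(diethoxyphosphoryl)-2-ethoxy-2-oxoethyl] ether of F2 | CCOC(=O)C(O[C@H]1C=C(C(=O)OC)C[C@@H](O[Si](C)(C)C(C)(C)C)[C@@H]1O)P(=O)(OCC)OCC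
F4 | step 7 | methyl (4aS,8R,8aR)-8-[(tert-butyldimethylsilyl)oxy]-3-(diethoxyphosphoryl)-2-oxo-2,3,4a,7,8,8a-hexahydro-1,4-benzodioxine-6-carboxylate | CCOP(=O)(OCC)C1O[C@H]2C=C(C(=O)OC)C[C@@H](O[Si](C)(C)C(C)(C)C)[C@@H]2OC1=O
F5 | step 12 | rac-3-[(2E,4E)-hexa-2,4-dienoyl]-4-hydroxy-1,5-dimethyl-6-oxocyclohexa-2,4-dien-1-yl chloroacetate | C/C=C/C=C/C(=O)C1=CC(C)(OC(=O)CCl)C(=O)C(C)=C1O
F6 | step 12 | O-chloroacetyl derivative of 21 (tertiary ester) | C/C=C/C=C/C(O)=C1/C(=O)[C@@]2(C)C(=O)[C@](C)(OC(=O)CCl)[C@@H]1C[C@]21O[C@H]2C=C(C(=O)OC)C[C@@H](O)[C@@H]2OC1=O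
F7 | step 12 | diastereomer of F6 with the mirror-image bicyclo[2.2.2]octane and spiro centre | C/C=C/C=C/C(O)=C1/C(=O)[C@]2(C)C(=O)[C@@](C)(OC(=O)CCl)[C@H]1C[C@@]21O[C@H]2C=C(C(=O)OC)C[C@@H](O)[C@@H]2OC1=O
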